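(The numbers are those of an exercise, and the outcome is calculated.)

Whether 1.5 h is a long time for this isothermal flask can be reckoned from its rates.

solid substrate 5.0 mM; protic impurity 1.50 mM; time 1.5 h

    starting material ⇌ target (K1 = 2.0, k1 = 0.0613 /s)
    target ⇌ isomer of the product A (K2 = 2.36, k2 = 0.0104 /s)
    isomer of the product A ⇌ isomer of the product B (K3 = 4.8, k3 = 0.228 /s)
    starting material + protic impurity → quenched substrate (k4 = 11.4 /M/s)
    solid substrate ⇌ starting material, rate k5*(cs5 - [starting material]) while solid is left; crystals form when [starting material] > cs5 (cs5 = 1.7 mM, k5 = 0.126 /s)

- given per volume of solution although it is solid: solid substrate
- at the start none of the solid substrate is in solution
- what has only dissolved of solid substrate counts as not reacted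
- the reaction counts as stopped when no species that holds the solid substrate changes by six tenths of a point or more over the second half of the time
- run time (flask): 1.5 h

* which holds at 1.5 h: what has brought the reaction to rest, or that it has not come to rest (for what has run out or reacted, a solid counts together with what of it has only dissolved) (all of the solid substrate has reacted / forward and back rates have come level / it is still moving)
* part of the solid substrate that has turned into other species by 1.5 h (what has only dissolved does not count)
* amount of target at 1.5 h, in percent of the solid substrate charged

Who takes the starting material first? At the charge each dissolved starting material goes to target at 0.0613 /s, faster than it is quenched at 0.0171 /s. As a rough figure for a one-way passage, with no return from target counted and the protic impurity taken at 0.750 mM throughout, about 12.2% of the charge is quenched, which leaves an estimated 0.888 mM of the protic impurity.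

How does this comparison drift? Once the reversible pool of starting material, target and both isomers has equilibrated, starting material is a share of 3.29% of it. With the pool near 3.50 mM, the impurity decays pseudo-first-order, and its quench half-life, ln 2 over the rate constant times that share times the pool, is 8.79 min. This is longer than the slowest relaxation, 0.780 min, so the pool stays equilibrated while the impurity goes.

Is the time enough? It holds 10.2 quench half-lives, and over the second half of the time this reckoning has the quenched substrate gain about 0.512% of the charge, inside the stopping margin. This reckoning therefore commits to rest by level rates, conversion 97.7% and target 4.61%.

The forecast says forward and back rates have come level, with conversion 97.7% (97.4% to 98%) and target 4.6% (4.3% to 4.9%), from “a relaxation of a few minutes that is long finished”.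

The simulation gives forward and back rates have come level, conversion 97.7% and target 4.61%.

In this flask the quench half-life carries the impurity from 0.314% of its charge at 0.750 h to 0.00903% at 1.50 h, and the table reads 0.00907%. The neighbouring flask, charged with 6.0 mM of protic impurity, or 1.20 equiv, gives conversion 99.9% and target 0.246%, with 21% of its impurity left. In that neighbouring flask starting material reads 1.80% of the remaining pool, less than the equilibrated share of 3.29%, and the same half-life formula, taken with that reading and the impurity left, puts the drain of its pool near 44.1 min.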